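**Strategy.** Everything rests on cutting the aryl ether bond between the pyran oxygen O1 (ring C) and C8a of ring A. The key step exploits that O1 also sits on C2, beside the carbinol C3, so C2 can be carried as a ketone: its enolate oxygen is arylated by the ortho bromide of ring A under palladium catalysis, giving a 2,4-diaryl-4H-chromene in one operation. The only stereocentre of the precursor, C4, comes from a rhodium-catalysed asymmetric conjugate addition of the ring D boronic acid to a chalcone and later steers hydroboration of the C2=C3 enol ether, which sets C2 and C3 all-trans. Hydrogenolysis of five benzyl ethers finishes the route.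

Key step: step 7

**Remarks on the chemistry.**
- Flavan numbering is used. Ring A is the benzo ring (C4a to C8a), ring B the catechol ring on C2, ring C the pyran ring, ring D the 2,4-dihydroxy-3-methoxyphenyl ring on C4.
- The descriptor at the diaryl carbon changes along the route (R in 12, S in 13 to 15, R in 16) only because substituent priorities change; the spatial arrangement is the same throughout.
- Assumption for step 6: rhodium–diene catalysts are taken to select the α-face of the enone, the (R,R) ligand serving the α-re face. The (S,S) ligand is therefore chosen for the required face (si at C-α and at C-β). If the chalcone behaves otherwise, the antipodal ligand is used.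

**Step 1**
Reactants: 1 2-bromo-4-hydroxybenzaldehyde
Product: 2 4-(benzyloxy)-2-bromobenzaldehyde
Conditions: BnBr (1.1 equiv), K2CO3 (1.5 equiv), DMF, rt
Reagents that add atoms: benzyl bromide, BrCc1ccccc1
Why: Williamson ether synthesis, in which the acidic phenol para to the aldehyde is alkylated by SN2 on the benzylic bromide.

**Step 2**
Reactants: 2 4-(benzyloxy)-2-bromobenzaldehyde; 3 1-[3,4-bis(benzyloxy)phenyl]ethan-1-one
Product: 5 (E)-3-[4-(benzyloxy)-2-bromophenyl]-1-[3,4-bis(benzyloxy)phenyl]prop-2-en-1-one, via aldol adduct 4 (not isolated)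
Conditions: KOH (0.5 equiv, aq.), EtOH/THF, rt
Reagents that add atoms: none
Why: Claisen–Schmidt condensation, in which the aldol adduct loses water by E1cB elimination to give the conjugated E-enone.

**Step 3**
Reactants: 6 2-methoxybenzene-1,3-diol
Product: 7 1,3-bis(benzyloxy)-2-methoxybenzene
Conditions: BnBr (2.3 equiv), K2CO3 (3 equiv), DMF, 60 °C
Reagents that add atoms: benzyl bromide, BrCc1ccccc1
Why: Double Williamson ether synthesis of the two equivalent phenols.

**Step 4**
Reactants: 7 1,3-bis(benzyloxy)-2-methoxybenzene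
Product: 8 1,3-bis(benzyloxy)-4-bromo-2-methoxybenzene
Conditions: NBS (1.0 equiv), MeCN, 0 °C to rt
Reagents that add atoms: N-bromosuccinimide, O=C1CCC(=O)N1Br
Why: Electrophilic aromatic bromination should occur at C4, which is para to one benzyloxy group and ortho to the other, whereas C5 is meta to both.

**Step 5**
Reactants: 8 1,3-bis(benzyloxy)-4-bromo-2-methoxybenzene
Product: 11 [2,4-bis(benzyloxy)-3-methoxyphenyl]boronic acid, via aryllithium 9 (not isolated), via lithium triisopropoxyborate 10 (not isolated)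
Conditions: n-BuLi (1.05 equiv), THF, −78 °C; B(OiPr)3 (1.5 equiv), −78 °C to rt; 1 M HCl
Reagents that add atoms: triisopropyl borate, CC(C)OB(OC(C)C)OC(C)C; water, O (hydroxyl oxygens on boron); n-butyllithium, [Li]CCCC (lithium in 9 and 10 only)
Why: Bromine–lithium exchange at −78 °C should outrun deprotonation of the benzyl ethers, and the aryllithium is trapped as the borate, which is hydrolysed to the boronic acid (lithiation–borylation).

**Step 6**
Reactants: 5 (E)-3-[4-(benzyloxy)-2-bromophenyl]-1-[3,4-bis(benzyloxy)phenyl]prop-2-en-1-one; 11 [2,4-bis(benzyloxy)-3-methoxyphenyl]boronic acid (2.5 equiv)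
Product: 12 (3R)-3-[4-(benzyloxy)-2-bromophenyl]-1-[3,4-bis(benzyloxy)phenyl]-3-[2,4-bis(benzyloxy)-3-methoxyphenyl]propan-1-one
Conditions: [RhCl(C2H4)2]2 (2.5 mol %), (S,S)-Ph-bod* [(1S,4S)-2,5-diphenylbicyclo[2.2.2]octa-2,5-diene] (5.5 mol %), KOH (0.5 equiv), dioxane/H2O 10:1, 50 °C
Reagents that add atoms: none
Why: Hayashi–Miyaura asymmetric 1,4-addition, in which the aryl group on monovalent rhodium inserts into the enone on the face left open by the chiral diene (si at C-β) and so sets the diaryl stereocentre, the aryl bromide being inert to the catalyst.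

**Step 7**
Reactants: 12 (3R)-3-[4-(benzyloxy)-2-bromophenyl]-1-[3,4-bis(benzyloxy)phenyl]-3-[2,4-bis(benzyloxy)-3-methoxyphenyl]propan-1-one
Product: 13 (4S)-7-(benzyloxy)-2-[3,4-bis(benzyloxy)phenyl]-4-[2,4-bis(benzyloxy)-3-methoxyphenyl]-4H-chromene
Conditions: Pd2(dba)3 (2.5 mol %), DPEphos (6 mol %), Cs2CO3 (2.2 equiv), toluene, 105 °C, argon
Reagents that add atoms: none
Why: Zerovalent palladium inserts into the C8a–Br bond of ring A, carbonate deprotonates the palladium-bound ketone at C3, and the O-bound enolate reductively eliminates the O1–C8a bond; this is an intramolecular enolate O-arylation (Buchwald–Hartwig-type C–O coupling) of the kind that turns ortho-haloaryl ketones into benzofurans and 4H-chromenes. Ring C closes in a formally 6-exo-trig mode at the sp2 carbon C8a, through reductive elimination from a seven-membered oxapalladacycle. No stereocentre is formed, and C4 is safe because it is β to the carbonyl and because its deprotonation in the product would give an 8π pyranyl anion that the weak base cannot reach. The selectivity needed is O- over C-arylation of the ambident enolate; the substrate secures it because C-arylation at C3 would close a four-membered benzocyclobutene ring, and the ketone can enolise only toward C3 since its other side carries ring B. The product is an enol ether with the C2=C3 bond exactly where C2–H and C3–OH are still missing.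

**Step 8**
Reactants: 13 (4S)-7-(benzyloxy)-2-[3,4-bis(benzyloxy)phenyl]-4-[2,4-bis(benzyloxy)-3-methoxyphenyl]-4H-chromene
Product: 15 (2R,3S,4S)-7-(benzyloxy)-2-[3,4-bis(benzyloxy)phenyl]-4-[2,4-bis(benzyloxy)-3-methoxyphenyl]-3,4-dihydro-2H-chromen-3-ol, via C3 borane 14 (not isolated)
Conditions: BH3·THF (3 equiv), THF, 0 °C to rt; then 3 M NaOH, 30% H2O2, 0 °C to rt
Reagents that add atoms: borane–tetrahydrofuran, B.C1CCOC1 (boron in 14 only); hydrogen peroxide, OO (the C3 oxygen)
Why: Hydroboration–oxidation of the cyclic enol ether puts boron on C3 (β to oxygen) and hydrogen on C2 in a syn addition from the face opposite the ring D aryl on C4, and oxidation with retention should give the 2,3-trans-3,4-trans alcohol.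

**Step 9**
Reactants: 15 (2R,3S,4S)-7-(benzyloxy)-2-[3,4-bis(benzyloxy)phenyl]-4-[2,4-bis(benzyloxy)-3-methoxyphenyl]-3,4-dihydro-2H-chromen-3-ol
Product: 16 (2R,3S,4R)-2-(3,4-dihydroxyphenyl)-4-(2,4-dihydroxy-3-methoxyphenyl)-3,4-dihydro-2H-chromene-3,7-diol
Conditions: H2 (1 atm), Pd(OH)2/C (20 wt %), THF/MeOH 1:1, rt
Reagents that add atoms: none
Why: Catalytic hydrogenolysis removes the five aryl benzyl ethers, while the methyl ether and the cyclic benzylic C2–O1 bond should survive at room temperature and atmospheric pressure.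

**Compound list**

1 | 2-bromo-4-hydroxybenzaldehyde | O=Cc1ccc(O)cc1Br | starting material
2 | 4-(benzyloxy)-2-bromobenzaldehyde | O=Cc1ccc(OCc2ccccc2)cc1Br | intermediate
3 | 1-[3,4-bis(benzyloxy)phenyl]ethan-1-one | CC(=O)c1ccc(OCc2ccccc2)c(OCc2ccccc2)c1 | starting material
4 | 3-[4-(benzyloxy)-2-bromophenyl]-1-[3,4-bis(benzyloxy)phenyl]-3-hydroxypropan-1-one (racemic aldol adduct, not isolated) | O=C(CC(O)c1ccc(OCc2ccccc2)cc1Br)c1ccc(OCc2ccccc2)c(OCc2ccccc2)c1 | intermediate
5 | (E)-3-[4-(benzyloxy)-2-bromophenyl]-1-[3,4-bis(benzyloxy)phenyl]prop-2-en-1-one | O=C(/C=C/c1ccc(OCc2ccccc2)cc1Br)c1ccc(OCc2ccccc2)c(OCc2ccccc2)c1 | intermediate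
6 | 2-methoxybenzene-1,3-diol | COc1c(O)cccc1O | starting material
7 | 1,3-bis(benzyloxy)-2-methoxybenzene | COc1c(OCc2ccccc2)cccc1OCc1ccccc1 | intermediate
8 | 1,3-bis(benzyloxy)-4-bromo-2-methoxybenzene | COc1c(OCc2ccccc2)ccc(Br)c1OCc1ccccc1 | intermediate
9 | [2,4-bis(benzyloxy)-3-methoxyphenyl]lithium (not isolated) | COc1c(OCc2ccccc2)ccc([Li])c1OCc1ccccc1 | intermediate
10 | lithium [2,4-bis(benzyloxy)-3-methoxyphenyl]triisopropoxyborate (not isolated) | [Li+].COc1c(OCc2ccccc2)ccc([B-](OC(C)C)(OC(C)C)OC(C)C)c1OCc1ccccc1 | intermediate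
11 | [2,4-bis(benzyloxy)-3-methoxyphenyl]boronic acid | COc1c(OCc2ccccc2)ccc(B(O)O)c1OCc1ccccc1 | intermediate
12 | (3R)-3-[4-(benzyloxy)-2-bromophenyl]-1-[3,4-bis(benzyloxy)phenyl]-3-[2,4-bis(benzyloxy)-3-methoxyphenyl]propan-1-one | COc1c(OCc2ccccc2)ccc([C@H](c2ccc(OCc3ccccc3)cc2Br)CC(=O)c2ccc(OCc3ccccc3)c(OCc3ccccc3)c2)c1OCc1ccccc1 | intermediate
13 | (4S)-7-(benzyloxy)-2-[3,4-bis(benzyloxy)phenyl]-4-[2,4-bis(benzyloxy)-3-methoxyphenyl]-4H-chromene | COc1c(OCc2ccccc2)ccc([C@@H]2c3ccc(OCc4ccccc4)cc3OC(c3ccc(OCc4ccccc4)c(OCc4ccccc4)c3)=C2)c1OCc1ccccc1 | intermediate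
14 | [(2S,3S,4S)-7-(benzyloxy)-2-[3,4-bis(benzyloxy)phenyl]-4-[2,4-bis(benzyloxy)-3-methoxyphenyl]-3,4-dihydro-2H-chromen-3-yl]borane (boron trans to ring D and cis to H on C2, not isolated) | COc1c(OCc2ccccc2)ccc([C@@H]2c3ccc(OCc4ccccc4)cc3O[C@H](c3ccc(OCc4ccccc4)c(OCc4ccccc4)c3)[C@H]2B)c1OCc1ccccc1 | intermediate
15 | (2R,3S,4S)-7-(benzyloxy)-2-[3,4-bis(benzyloxy)phenyl]-4-[2,4-bis(benzyloxy)-3-methoxyphenyl]-3,4-dihydro-2H-chromen-3-ol | COc1c(OCc2ccccc2)ccc([C@@H]2c3ccc(OCc4ccccc4)cc3O[C@H](c3ccc(OCc4ccccc4)c(OCc4ccccc4)c3)[C@H]2O)c1OCc1ccccc1 | intermediate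
16 | (2R,3S,4R)-2-(3,4-dihydroxyphenyl)-4-(2,4-dihydroxy-3-methoxyphenyl)-3,4-dihydro-2H-chromene-3,7-diol | COc1c(O)ccc([C@@H]2c3ccc(O)cc3O[C@H](c3ccc(O)c(O)c3)[C@H]2O)c1O | target

**Step count.** Total: 9 steps. Longest linear sequence: 7 steps (steps 3, 4, 5, 6, 7, 8, 9).

**Steps most likely to fail**

1. Step 7. Reductive elimination of the aryl–oxygen bond from the palladium enolate may be slower than protodebromination of the arylpalladium intermediate or its C–H arylation onto ring D, so that little chromene forms. The fallback sets out from 12 and comes back at 13. The bromide is first hydroxylated under palladium catalysis (Pd2(dba)3, tBuXPhos, KOH, dioxane/H2O, 100 °C) to give (3S)-3-[4-(benzyloxy)-2-hydroxyphenyl]-1-[3,4-bis(benzyloxy)phenyl]-3-[2,4-bis(benzyloxy)-3-methoxyphenyl]propan-1-one F1. Catalytic p-TsOH in toluene at rt should then close the cyclic hemiketal (4S)-7-(benzyloxy)-2-[3,4-bis(benzyloxy)phenyl]-4-[2,4-bis(benzyloxy)-3-methoxyphenyl]-3,4-dihydro-2H-chromen-2-ol F2 and dehydrate it to 13. In this variant the O1–C8a bond is still made on the same bromide by C–O coupling, but the ring then closes at O1–C2 by an established cyclodehydration.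

2. Step 6. Protodeboronation of the hindered ortho-alkoxy boronic acid may outrun insertion into the ortho-bromo-substituted enone, or the catalyst may discriminate the enone faces poorly. The fallback sets out from 2 and 8 and comes back at 12, using auxiliary control instead of catalyst control.
   - Knoevenagel–Doebner condensation of 2 with malonic acid (pyridine, cat. piperidine, 90 °C) should give, through 2-{[4-(benzyloxy)-2-bromophenyl]methylidene}propanedioic acid F3, (E)-3-[4-(benzyloxy)-2-bromophenyl]prop-2-enoic acid F4.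
   - Its mixed pivalic anhydride F5 (PivCl, Et3N, THF, −20 °C) acylates (S)-4-phenyl-1,3-oxazolidin-2-one (LiCl, rt) to give (4S)-3-[(E)-3-[4-(benzyloxy)-2-bromophenyl]prop-2-enoyl]-4-phenyl-1,3-oxazolidin-2-one F6.
   - [2,4-Bis(benzyloxy)-3-methoxyphenyl]magnesium bromide F7 (from 8, Mg, THF) with CuBr·SMe2 (THF/Me2S, −40 °C) should add to the magnesium-chelated syn-s-cis imide on the face opposite the 4-phenyl group, which is the si face at C-β. This gives (4S)-3-[(3R)-3-[4-(benzyloxy)-2-bromophenyl]-3-[2,4-bis(benzyloxy)-3-methoxyphenyl]propanoyl]-4-phenyl-1,3-oxazolidin-2-one F8.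
   - AlMe3 with MeNH(OMe)·HCl (CH2Cl2, 0 °C) converts F8 into (3R)-3-[4-(benzyloxy)-2-bromophenyl]-3-[2,4-bis(benzyloxy)-3-methoxyphenyl]-N-methoxy-N-methylpropanamide F9 and releases the auxiliary.
   - [3,4-Bis(benzyloxy)phenyl]magnesium bromide F10 (from commercial 4-bromo-1,2-bis(benzyloxy)benzene, Brc1ccc(OCc2ccccc2)c(OCc2ccccc2)c1, Mg, THF, 0 °C) adds once to F9 to give 12.

3. Step 8. The C3 borane may undergo β-alkoxy elimination with opening of ring C, or borane may add too slowly to the hindered trisubstituted enol ether. The fallback sets out from 13 and comes back at 15.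
   - Dihydroxylation with OsO4 (2 mol %) and NMO in acetone/H2O should add both hydroxyl groups on the face opposite ring D. This gives (3S,4S)-7-(benzyloxy)-2-[3,4-bis(benzyloxy)phenyl]-4-[2,4-bis(benzyloxy)-3-methoxyphenyl]-3,4-dihydro-2H-chromene-2,3-diol F11, a hemiketal in equilibrium with its open α-hydroxy ketone.
   - NaBH4 (MeOH, 0 °C) reduces the open form to (2S,3S)-3-[4-(benzyloxy)-2-hydroxyphenyl]-1-[3,4-bis(benzyloxy)phenyl]-3-[2,4-bis(benzyloxy)-3-methoxyphenyl]propane-1,2-diol F12; the configuration at C1 is immaterial.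
   - Catalytic p-TsOH (CH2Cl2, rt) ionises the benzylic carbinol, whose cation is stabilised by the para benzyloxy group of ring B. The ring A phenol then closes ring C with the aryl group trans to the C3 hydroxyl, as in the acid cyclisation of 1-aryl-3-(2-hydroxyaryl)propane-1,2-diols to 2,3-trans-flavan-3-ols, to give 15.

**Further compounds**

F1 | step 7 | (3S)-3-[4-(benzyloxy)-2-hydroxyphenyl]-1-[3,4-bis(benzyloxy)phenyl]-3-[2,4-bis(benzyloxy)-3-methoxyphenyl]propan-1-one | COc1c(OCc2ccccc2)ccc([C@H](c2ccc(OCc3ccccc3)cc2O)CC(=O)c2ccc(OCc3ccccc3)c(OCc3ccccc3)c2)c1OCc1ccccc1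
F2 | step 7 | (4S)-7-(benzyloxy)-2-[3,4-bis(benzyloxy)phenyl]-4-[2,4-bis(benzyloxy)-3-methoxyphenyl]-3,4-dihydro-2H-chromen-2-ol (both C2 epimers) | COc1c(OCc2ccccc2)ccc([C@@H]2c3ccc(OCc4ccccc4)cc3OC(O)(c3ccc(OCc4ccccc4)c(OCc4ccccc4)c3)C2)c1OCc1ccccc1
F3 | step 6 | 2-{[4-(benzyloxy)-2-bromophenyl]methylidene}propanedioic acid | OC(=O)C(=Cc1ccc(OCc2ccccc2)cc1Br)C(O)=O
F4 | step 6 | (E)-3-[4-(benzyloxy)-2-bromophenyl]prop-2-enoic acid | OC(=O)/C=C/c1ccc(OCc2ccccc2)cc1Br
F5 | step 6 | (E)-3-[4-(benzyloxy)-2-bromophenyl]prop-2-enoic 2,2-dimethylpropanoic anhydride | CC(C)(C)C(=O)OC(=O)/C=C/c1ccc(OCc2ccccc2)cc1Br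
F6 | step 6 | (4S)-3-[(E)-3-[4-(benzyloxy)-2-bromophenyl]prop-2-enoyl]-4-phenyl-1,3-oxazolidin-2-one | O=C(/C=C/c1ccc(OCc2ccccc2)cc1Br)N1[C@@H](c2ccccc2)COC1=O
F7 | step 6 | [2,4-bis(benzyloxy)-3-methoxyphenyl]magnesium bromide | COc1c(OCc2ccccc2)ccc([Mg]Br)c1OCc1ccccc1
F8 | step 6 | (4S)-3-[(3R)-3-[4-(benzyloxy)-2-bromophenyl]-3-[2,4-bis(benzyloxy)-3-methoxyphenyl]propanoyl]-4-phenyl-1,3-oxazolidin-2-one | COc1c(OCc2ccccc2)ccc([C@H](c2ccc(OCc3ccccc3)cc2Br)CC(=O)N2[C@@H](c3ccccc3)COC2=O)c1OCc1ccccc1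
F9 | step 6 | (3R)-3-[4-(benzyloxy)-2-bromophenyl]-3-[2,4-bis(benzyloxy)-3-methoxyphenyl]-N-methoxy-N-methylpropanamide | COc1c(OCc2ccccc2)ccc([C@H](c2ccc(OCc3ccccc3)cc2Br)CC(=O)N(C)OC)c1OCc1ccccc1
F10 | step 6 | [3,4-bis(benzyloxy)phenyl]magnesium bromide | Br[Mg]c1ccc(OCc2ccccc2)c(OCc2ccccc2)c1
F11 | step 8 | (3S,4S)-7-(benzyloxy)-2-[3,4-bis(benzyloxy)phenyl]-4-[2,4-bis(benzyloxy)-3-methoxyphenyl]-3,4-dihydro-2H-chromene-2,3-diol (both C2 epimers) | COc1c(OCc2ccccc2)ccc([C@@H]2c3ccc(OCc4ccccc4)cc3OC(O)(c3ccc(OCc4ccccc4)c(OCc4ccccc4)c3)[C@H]2O)c1OCc1ccccc1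
F12 | step 8 | (2S,3S)-3-[4-(benzyloxy)-2-hydroxyphenyl]-1-[3,4-bis(benzyloxy)phenyl]-3-[2,4-bis(benzyloxy)-3-methoxyphenyl]propane-1,2-diol (both C1 epimers) | COc1c(OCc2ccccc2)ccc([C@H](c2ccc(OCc3ccccc3)cc2O)[C@H](O)C(O)c2ccc(OCc3ccccc3)c(OCc3ccccc3)c2)c1OCc1ccccc1
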